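**Retrosynthetic overview**
- Enabling feature: in the six-membered quinone ring, the C(indol-3-yl)=C(OMe) edge lies between the two carbonyl carbons with a 1,4-relationship of its substituents to the second C(OMe)=C(aryl) edge. This edge is the retron of a polarized aryl ynol ether, and the other four ring carbons, C(=O)–C(OMe)=C(7-prenylindol-3-yl)–C(H, later =O), are the four carbons of a 3-aryl-4-methoxycyclobutenone, that is, of a vinylketene.
- Disconnection: N-Boc removal and para-oxidation lead back to a pentasubstituted phenol 22. This comes in one operation from cyclobutenone 12 and ynol ether 17 by a vinylketene/alkyne benzannulation.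
- Cyclobutenone 12 comes from 7-prenylindole (Stille coupling) by 3-iodination, N-Boc protection and addition of the 3-indolyl Grignard reagent to 3-ethoxy-4-methoxycyclobutenone 9 (ketene/ethoxyethyne [2+2]) with acidic carbonyl transposition. Ynol ether 17 comes from a Negishi coupling.
- Ring order: both indole rings are bought; the four-membered ring is made in step 4, opened and grown into the benzene ring in step 7, and oxidized to the quinone in step 8.

Key step: step 7

Remark on the chemistry: the target has no stereocentre. The sp3 centres of the four-membered-ring intermediates are racemic and vanish on aromatization. The enol ether geometries drawn for 18, 19 and 20 are those expected from outward rotation of the methoxy group.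

**Step 1**
Reactants: 1 7-bromo-1H-indole; 2 tributyl(3-methylbut-2-en-1-yl)stannane
Product: 3 7-(3-methylbut-2-en-1-yl)-1H-indole
Conditions: Pd(PPh3)4 (5 mol %), DMF, 100 °C
Reagents that add atoms: none
Why: Stille coupling, in which reductive elimination at the less hindered primary terminus of the prenyl palladium intermediate should give the linear prenyl arene, the free N–H being tolerated.

**Step 2**
Reactants: 3 7-(3-methylbut-2-en-1-yl)-1H-indole
Product: 4 3-iodo-7-(3-methylbut-2-en-1-yl)-1H-indole
Conditions: I2 (1.0 equiv), KOH, DMF, 0 °C to rt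
Reagents that add atoms: iodine, [I][I]
Why: Electrophilic iodination of the indolyl anion at C-3 should be much faster than any reaction of iodine with the trisubstituted alkene.

**Step 3**
Reactants: 4 3-iodo-7-(3-methylbut-2-en-1-yl)-1H-indole
Product: 5 tert-butyl 3-iodo-7-(3-methylbut-2-en-1-yl)indole-1-carboxylate
Conditions: Boc2O, DMAP (cat.), MeCN, rt
Reagents that add atoms: di-tert-butyl dicarbonate, CC(C)(C)OC(=O)OC(=O)OC(C)(C)C
Why: DMAP-catalysed N-acylation gives the carbamate, which stabilizes the 3-iodoindole and deactivates the indole for the later organometallic and ketene chemistry.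

**Step 4**
Reactants: 6 methoxyacetyl chloride; 7 ethoxyethyne
Product: 9 3-ethoxy-4-methoxycyclobut-2-en-1-one (racemic), via methoxyketene 8 (not isolated)
Conditions: Et3N, Et2O, 0 °C to rt, slow addition of 6
Reagents that add atoms: none
Why: Dehydrochlorination gives methoxyketene, which undergoes the thermal ketene/alkoxyalkyne [2+2] cycloaddition with the nucleophilic terminal alkyne carbon bonding to the ketene carbonyl carbon, so that ethoxy ends at C-3 and methoxy at the racemic C-4.

**Step 5**
Reactants: 5 tert-butyl 3-iodo-7-(3-methylbut-2-en-1-yl)indole-1-carboxylate; 9 3-ethoxy-4-methoxycyclobut-2-en-1-one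
Product: 12 tert-butyl 3-(4-methoxy-3-oxocyclobut-1-en-1-yl)-7-(3-methylbut-2-en-1-yl)indole-1-carboxylate (racemic), via indol-3-ylmagnesium chloride 10 (not isolated), via tertiary cyclobutenol 11 (not isolated)
Conditions: i-PrMgCl·LiCl, THF, −40 °C; 9, LaCl3·2LiCl, −40 to 0 °C; then 1 M HCl, THF, 0 °C
Reagents that add atoms: water, O
Why: Iodine–magnesium exchange, lanthanum-assisted 1,2-addition to the vinylogous ester carbonyl and acid-mediated 1,3-carbonyl transposition with loss of ethanol (Stork–Danheiser sequence) should give the 3-aryl-4-methoxycyclobutenone, whose C-4 centre stays racemic.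

**Step 6**
Reactants: 13 2-chloro-1,1-dimethoxyethane; 14 tert-butyl 3-iodoindole-1-carboxylate
Product: 17 tert-butyl 3-(methoxyethynyl)indole-1-carboxylate, via lithium methoxyacetylide 15 (not isolated), via (methoxyethynyl)zinc chloride 16 (not isolated)
Conditions: 13, LiNEt2 (3 equiv, from n-BuLi and Et2NH), THF, 0 °C; ZnCl2, 0 °C; then 14, Pd(PPh3)4 (5 mol %), THF, rt
Reagents that add atoms: none
Why: Threefold base-induced elimination of the chloroacetal gives lithium methoxyacetylide, which after transmetalation to zinc should couple with the aryl iodide under zerovalent palladium catalysis (Negishi coupling), a known entry to aryl alkynyl ethers.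

**Step 7**
Reactants: 12 tert-butyl 3-(4-methoxy-3-oxocyclobut-1-en-1-yl)-7-(3-methylbut-2-en-1-yl)indole-1-carboxylate; 17 tert-butyl 3-(methoxyethynyl)indole-1-carboxylate
Product: 22 2-[1-(tert-butoxycarbonyl)indol-3-yl]-3,6-dimethoxy-5-[1-(tert-butoxycarbonyl)-7-(3-methylbut-2-en-1-yl)indol-3-yl]phenol, via vinylketene 18 (not isolated), via 4-alkenylcyclobutenone 19 (not isolated), via dienylketene 20 (not isolated), via cyclohexa-2,4-dienone 21 (not isolated)
Conditions: 17 (1.3 equiv), toluene, 80 °C then 110 °C, argon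
Reagents that add atoms: none
Why: Heating 12 opens the four-membered ring by 4π-electrocyclic cleavage of the C(=O)–CH(OMe) bond (methoxy rotating outward) to vinylketene 18, and ynol ether 17 then adds across the ketene C=C bond in a regiospecific [2+2] cycloaddition in which its nucleophilic, indolyl-bearing carbon bonds to the ketene carbonyl carbon and its methoxy-bearing carbon to the ketene α-carbon, giving 19. A second 4π-opening gives dienylketene 20, whose thermal disrotatory 6π-electrocyclization re-forms the C(=O)–CH(OMe) bond and so closes the six-membered ring (21), and tautomerization should deliver phenol 22. The closest known reaction type is the Danheiser benzannulation of cyclobutenones with alkoxy- and siloxyalkynes. No stereocentre survives, because the sp3 centres of 12, 19 and 21 are racemic and are erased on aromatization. The one selectivity needed is the orientation of the alkyne, and it is fixed by the ynol ether polarization (oxocarbenium character at the methoxy carbon in the [2+2] transition state), which places the two methoxy groups para and the two indolyl groups para. The Boc groups deactivate both indole C2=C3 bonds, the prenyl alkene is far less nucleophilic than the ynol ether, and the methyl ynol ether has no β-hydrogen for a retro-ene loss to a ketene.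

**Step 8**
Reactants: 22 2-[1-(tert-butoxycarbonyl)indol-3-yl]-3,6-dimethoxy-5-[1-(tert-butoxycarbonyl)-7-(3-methylbut-2-en-1-yl)indol-3-yl]phenol
Product: 23 2,5-dimethoxy-3-[1-(tert-butoxycarbonyl)indol-3-yl]-6-[1-(tert-butoxycarbonyl)-7-(3-methylbut-2-en-1-yl)indol-3-yl]-1,4-benzoquinone
Conditions: (KSO3)2NO (2.5 equiv), KH2PO4, acetone–H2O, rt
Reagents that add atoms: potassium nitrosodisulfonate (Fremy's salt), [K+].[K+].[O]N(S(=O)(=O)[O-])S(=O)(=O)[O-]
Why: Teuber oxidation, in which the nitrosodisulfonate radical abstracts the phenolic hydrogen and a second equivalent delivers oxygen to the only free ring position, para to the hydroxyl group, so that only the para-quinone can form while the N-Boc indoles and the prenyl alkene stay untouched.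

**Step 9**
Reactants: 23 2,5-dimethoxy-3-[1-(tert-butoxycarbonyl)indol-3-yl]-6-[1-(tert-butoxycarbonyl)-7-(3-methylbut-2-en-1-yl)indol-3-yl]-1,4-benzoquinone
Product: 24 2,5-dimethoxy-3-(1H-indol-3-yl)-6-[7-(3-methylbut-2-en-1-yl)-1H-indol-3-yl]-1,4-benzoquinone (CNP0256613.0)
Conditions: K2CO3, MeOH–THF, rt
Reagents that add atoms: none
Why: Base-catalysed methanolysis of the two indole carbamates (acyl transfer to methoxide) should be easy on the electron-poor quinone-bound indoles, and methoxide exchange at the two methoxy-bearing quinone carbons is degenerate.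

**Compound list**
1 | 7-bromo-1H-indole | Brc1cccc2cc[nH]c12 | starting material
2 | tributyl(3-methylbut-2-en-1-yl)stannane | CCCC[Sn](CCCC)(CCCC)CC=C(C)C | starting material
3 | 7-(3-methylbut-2-en-1-yl)-1H-indole | CC(C)=CCc1cccc2cc[nH]c12 | intermediate
4 | 3-iodo-7-(3-methylbut-2-en-1-yl)-1H-indole | CC(C)=CCc1cccc2c(I)c[nH]c12 | intermediate
5 | tert-butyl 3-iodo-7-(3-methylbut-2-en-1-yl)indole-1-carboxylate | CC(C)=CCc1cccc2c(I)cn(C(=O)OC(C)(C)C)c12 | intermediate
6 | methoxyacetyl chloride | COCC(Cl)=O | starting material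
7 | ethoxyethyne | CCOC#C | starting material
8 | methoxyketene | COC=C=O | intermediate
9 | 3-ethoxy-4-methoxycyclobut-2-en-1-one (racemic) | CCOC1=CC(=O)C1OC | intermediate
10 | [1-(tert-butoxycarbonyl)-7-(3-methylbut-2-en-1-yl)indol-3-yl]magnesium chloride | CC(C)=CCc1cccc2c([Mg]Cl)cn(C(=O)OC(C)(C)C)c12 | intermediate
11 | tert-butyl 3-(3-ethoxy-1-hydroxy-4-methoxycyclobut-2-en-1-yl)-7-(3-methylbut-2-en-1-yl)indole-1-carboxylate (racemic, diastereomer mixture) | CCOC1=CC(O)(c2cn(C(=O)OC(C)(C)C)c3c(CC=C(C)C)cccc23)C1OC | intermediate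
12 | tert-butyl 3-(4-methoxy-3-oxocyclobut-1-en-1-yl)-7-(3-methylbut-2-en-1-yl)indole-1-carboxylate (racemic) | COC1C(=O)C=C1c1cn(C(=O)OC(C)(C)C)c2c(CC=C(C)C)cccc12 | intermediate
13 | 2-chloro-1,1-dimethoxyethane (chloroacetaldehyde dimethyl acetal) | COC(CCl)OC | starting material
14 | tert-butyl 3-iodoindole-1-carboxylate | CC(C)(C)OC(=O)n1cc(I)c2ccccc12 | starting material
15 | lithium methoxyacetylide | [Li]C#COC | intermediate
16 | (methoxyethynyl)zinc chloride | Cl[Zn]C#COC | intermediate
17 | tert-butyl 3-(methoxyethynyl)indole-1-carboxylate | COC#Cc1cn(C(=O)OC(C)(C)C)c2ccccc12 | intermediate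
18 | tert-butyl 3-[(1Z)-1-methoxy-4-oxobuta-1,3-dien-2-yl]-7-(3-methylbut-2-en-1-yl)indole-1-carboxylate (vinylketene) | O=C=C/C(=C/OC)c1cn(C(=O)OC(C)(C)C)c2c(CC=C(C)C)cccc12 | intermediate
19 | 4-alkenylcyclobutenone: 2-[1-Boc-indol-3-yl]-3-methoxy-4-[(Z)-2-methoxy-1-(1-Boc-7-prenylindol-3-yl)ethenyl]cyclobut-2-en-1-one (racemic) | CO/C=C(\c1cn(C(=O)OC(C)(C)C)c2c(CC=C(C)C)cccc12)C1C(=O)C(c2cn(C(=O)OC(C)(C)C)c3ccccc23)=C1OC | intermediate
20 | dienylketene: 2-[1-Boc-indol-3-yl]-3,6-dimethoxy-5-(1-Boc-7-prenylindol-3-yl)hexa-1,3,5-trien-1-one, ketene and enol ether termini cis across the central double bond | O=C=C(c1cn(C(=O)OC(C)(C)C)c2ccccc12)/C(OC)=C\C(=C\OC)c1cn(C(=O)OC(C)(C)C)c2c(CC=C(C)C)cccc12 | intermediate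
21 | 2-[1-Boc-indol-3-yl]-3,6-dimethoxy-5-(1-Boc-7-prenylindol-3-yl)cyclohexa-2,4-dien-1-one (racemic) | COC1C(=O)C(c2cn(C(=O)OC(C)(C)C)c3ccccc23)=C(OC)C=C1c1cn(C(=O)OC(C)(C)C)c2c(CC=C(C)C)cccc12 | intermediate
22 | 2-[1-(tert-butoxycarbonyl)indol-3-yl]-3,6-dimethoxy-5-[1-(tert-butoxycarbonyl)-7-(3-methylbut-2-en-1-yl)indol-3-yl]phenol | COc1cc(-c2cn(C(=O)OC(C)(C)C)c3c(CC=C(C)C)cccc23)c(OC)c(O)c1-c1cn(C(=O)OC(C)(C)C)c2ccccc12 | intermediate
23 | 2,5-dimethoxy-3-[1-(tert-butoxycarbonyl)indol-3-yl]-6-[1-(tert-butoxycarbonyl)-7-(3-methylbut-2-en-1-yl)indol-3-yl]-1,4-benzoquinone | COC1=C(c2cn(C(=O)OC(C)(C)C)c3ccccc23)C(=O)C(OC)=C(c2cn(C(=O)OC(C)(C)C)c3c(CC=C(C)C)cccc23)C1=O | intermediate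
24 | 2,5-dimethoxy-3-(1H-indol-3-yl)-6-[7-(3-methylbut-2-en-1-yl)-1H-indol-3-yl]-1,4-benzoquinone (CNP0256613.0) | COC1=C(c2c[nH]c3ccccc23)C(=O)C(OC)=C(c2c[nH]c3c(CC=C(C)C)cccc23)C1=O | target

**Step count and risks**
Total steps: 9. Longest linear sequence: 7 steps (steps 1, 2, 3, 5, 7, 8, 9, from 7-bromoindole).

Steps most likely to fail:

1. Step 7 (benzannulation). The transient vinylketene may be consumed unproductively, by dimerization or by acylating the product phenol, or the ynol ether may decay thermally before the [2+2] event, so that the cascade does not reach the arene. In the fallback the six-membered ring is not built but bought as a quinone, and the two indoles are attached one after the other by acid-promoted conjugate addition. It sets out from 3 and comes back at 24. Indole adds through C-3 to 2,5-dichloro-1,4-benzoquinone (HCl, THF, rt) to give 2,5-dichloro-3-(1H-indol-3-yl)benzene-1,4-diol F1, which DDQ oxidizes in the same flask to 2,5-dichloro-3-(1H-indol-3-yl)-1,4-benzoquinone F2. Compound 3 then adds to the only free ring position of F2 (AcOH, THF, rt) to give 2,5-dichloro-3-(1H-indol-3-yl)-6-[7-(3-methylbut-2-en-1-yl)-1H-indol-3-yl]benzene-1,4-diol F3, which DDQ oxidizes to 2,5-dichloro-3-(1H-indol-3-yl)-6-[7-(3-methylbut-2-en-1-yl)-1H-indol-3-yl]-1,4-benzoquinone F4. NaOH in MeOH at reflux followed by acidification should exchange both chlorides to give 2,5-dihydroxy-3-(1H-indol-3-yl)-6-[7-(3-methylbut-2-en-1-yl)-1H-indol-3-yl]-1,4-benzoquinone F5. Me3SiCHN2 in MeOH–toluene should then methylate the two acidic quinone hydroxyl groups and give 24.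

2. Step 6 (ynol ether by Negishi coupling). The lithium methoxyacetylide or the ynol ether product may be lost through hydration or oligomerization, or the transmetalation and coupling at the electron-rich C-3 iodide may be too slow. In the fallback the triple bond is made by elimination instead of cross-coupling. It sets out from 14 and comes back at 17. Iodine–magnesium exchange (i-PrMgCl·LiCl, THF, −40 °C) gives [1-(tert-butoxycarbonyl)indol-3-yl]magnesium chloride F6, which is acylated with N-methoxy-N-methyl-2-methoxyacetamide to tert-butyl 3-(2-methoxyacetyl)indole-1-carboxylate F7. LiN(SiMe3)2 and PhNTf2 (THF, −78 °C) should give, through the chelated Z-enolate, tert-butyl 3-[(Z)-2-methoxy-1-(trifluoromethylsulfonyloxy)ethenyl]indole-1-carboxylate F8. KOt-Bu (THF, −78 °C) should effect anti-elimination of triflate to 17.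

3. Step 5 (Grignard addition and transposition). The indolylmagnesium species may attack its own carbamate, the 1,2-addition to the vinylogous ester may be poor, or the 4-methoxycyclobutenone may ring-open during the acidic transposition and isolation. In the fallback the aryl–cyclobutenone bond is made by electrophilic substitution of the free indole instead of by an organometallic addition. It sets out from 3 (with 9) and comes back at 12. Sc(OTf)3 (10 mol %, MeCN, 0 °C) activates 9 for attack of indole C-3 at the ethoxy-bearing carbon; loss of ethanol gives 4-methoxy-3-[7-(3-methylbut-2-en-1-yl)-1H-indol-3-yl]cyclobut-2-en-1-one F9. Boc2O with catalytic DMAP (MeCN, rt) then gives 12.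

**Further compounds**
F1 | step 7 | 2,5-dichloro-3-(1H-indol-3-yl)benzene-1,4-diol | Oc1cc(Cl)c(O)c(-c2c[nH]c3ccccc23)c1Cl
F2 | step 7 | 2,5-dichloro-3-(1H-indol-3-yl)-1,4-benzoquinone | O=C1C=C(Cl)C(=O)C(c2c[nH]c3ccccc23)=C1Cl
F3 | step 7 | 2,5-dichloro-3-(1H-indol-3-yl)-6-[7-(3-methylbut-2-en-1-yl)-1H-indol-3-yl]benzene-1,4-diol | Oc1c(Cl)c(-c2c[nH]c3ccccc23)c(O)c(Cl)c1-c1c[nH]c2c(CC=C(C)C)cccc12
F4 | step 7 | 2,5-dichloro-3-(1H-indol-3-yl)-6-[7-(3-methylbut-2-en-1-yl)-1H-indol-3-yl]-1,4-benzoquinone | O=C1C(c2c[nH]c3c(CC=C(C)C)cccc23)=C(Cl)C(=O)C(c2c[nH]c3ccccc23)=C1Cl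
F5 | step 7 | 2,5-dihydroxy-3-(1H-indol-3-yl)-6-[7-(3-methylbut-2-en-1-yl)-1H-indol-3-yl]-1,4-benzoquinone | O=C1C(c2c[nH]c3c(CC=C(C)C)cccc23)=C(O)C(=O)C(c2c[nH]c3ccccc23)=C1O
F6 | step 6 | [1-(tert-butoxycarbonyl)indol-3-yl]magnesium chloride | CC(C)(C)OC(=O)n1cc([Mg]Cl)c2ccccc12
F7 | step 6 | tert-butyl 3-(2-methoxyacetyl)indole-1-carboxylate | COCC(=O)c1cn(C(=O)OC(C)(C)C)c2ccccc12
F8 | step 6 | tert-butyl 3-[(Z)-2-methoxy-1-(trifluoromethylsulfonyloxy)ethenyl]indole-1-carboxylate | CO/C=C(\OS(=O)(=O)C(F)(F)F)c1cn(C(=O)OC(C)(C)C)c2ccccc12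
F9 | step 5 | 4-methoxy-3-[7-(3-methylbut-2-en-1-yl)-1H-indol-3-yl]cyclobut-2-en-1-one (racemic) | COC1C(=O)C=C1c1c[nH]c2c(CC=C(C)C)cccc12
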